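## Analysis of the target

The target (25) is a depside: two benzene rings joined by an aryl ester, with no stereocentre. Ring A is a 2-hydroxy-4-methoxybenzoyl unit carrying a 2-oxopentyl chain at C6. Ring B is 2-hydroxy-6-propylbenzoic acid, acylated by ring A at O4. The ester carbonyl on ring A lies between the C2 hydroxyl and the C6 side chain, so it is hard to make by acylation, yet as a phenyl-type ester it is readily cleaved by nucleophiles. The oxygen of the side-chain ketone (as enol, or as the corresponding carbinol) can reach that carbonyl through a six-membered ring and expel ring B as a lactone forms, so strong acid, base and heat must be avoided late in the route. The salicylic acid of ring B decarboxylates on heating, and of the three phenolic oxygens only O4 of ring A is methylated. The strategy rests on the pattern of ring A: C1 (acyl), C2 (OH), C4 (OMe) and C6 (alkyl) is what a 1-silyloxy-1,3-dimethoxybutadiene delivers onto the two carbons of an alk-2-ynoate, and the ester oxygen of that ynoate can already be O4 of ring B.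

## Retrosynthetic reasoning

**25 back to 24.** The first cut is the O–benzyl bond of the ring B ester. A free carboxylic acid would quench the organometallics and the diene and would itself be activated in the esterification, so it stays masked to the end. The forward step is a neutral hydrogenolysis that must leave the aryl ester and the side-chain ketone untouched.

**24 back to 23 and 22.** The side-chain carbonyl is traced to a secondary carbinol and then to its silyl ether. A ketone cannot be carried here: in an ynoate it would flank a doubly activated propargylic CH2 and isomerize to an allenone, and next to the finished ring A its enol can lactonize onto the aryl ester. The forward steps must free the carbinol of 23 and oxidize it quickly near neutrality, because 23 is the one intermediate in which a hydroxyl can reach the ester carbonyl.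

**22 back to 15 and 18.** This is the central disconnection. Ring A is opened at C1–C2 and C5–C6, returning C1 and C6 with their substituents to the triple bond of 15 and the other four carbons with both oxygens to 18. Cutting here, and not at the depside ester, means the di-ortho-substituted ester is never made by acylation, and O2 and O4 arrive already differentiated as silyl ether and methyl ether. The forward reaction must place the ketene acetal carbon of 18 on the α-carbon of the ynoate, aromatize adduct 20 by loss of a methoxy group, and tolerate the chelated ring B phenol, which is expected to be silylated in passing (19, 21).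

**15 back to 8 and 13.** The acyl–O4 bond is cut while the acid is still an unhindered alk-2-ynoic acid. In 13 the C2 hydroxyl is tied in a hydrogen bond to the ester carbonyl, so the esterification only has to follow the innate preference for O4.

**8 back to 5, 4, 1 and 2.** The carboxyl carbon is removed from the alkyne terminus (C1–C2 of the ynoic acid), leaving silyl ether 5 of homopropargylic alcohol 4. Alcohol 4 is cut at the bond that becomes C4–C5 of the acid, giving aldehyde 1 and propargyl halide 2. Both forward reactions are additions of a metalated carbon (3, then 6) to an electrophile; the racemic carbinol they create does not matter.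

**13 back to 11 and 9.** The benzyl group is removed and the carboxyl carbon is cut from C1 of ring B, leading to resorcinol 9. The forward carboxylation must go to the ring carbon between a hydroxyl and the propyl group, not between the two hydroxyls.

**18 back to 16.** The O–Si bond is cut. The forward reaction is γ-deprotonation of enoate 16 and O-silylation of dienolate 17.

## Alternatives that were turned down

**Alternative 1:** ring B is cut at C1–C6 and C2–C3 into dibenzyl malonate A1 and (E)-hept-3-en-2-one A2.
- Forward key step: under a benzyloxide base, A1 adds to A2 in a Michael reaction and the methyl ketone enolate closes on one ester in a Claisen condensation. This gives the racemic trans cyclohexane-1,3-dione A3, which is dehydrogenated to 13.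
- For: the materials are cheap, the benzyl ester is present from the start, and the carboxyl position on ring B is fixed by construction. On that last point it is stronger than the chosen route, which relies on a directed carboxylation of 9.
- Against: the ring-forming step is spent on the easy half, since 9 is purchasable and two steps from 13. Aromatization of A3 by halogenation and elimination risks nuclear halogenation and ester exchange. Ring A, the hindered ester and the ketone remain unsolved.
- Comparison: both routes reach 13 in two operations, so there is no gain in step count. The chosen strategy uses its ring construction where the oxygen pattern of ring A and the depside link are set together.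

**Alternative 2:** ring A is cut at the C6–CH2 bond, with the keto acid stored as an isocoumarin.
- Forward key step: [Cp*RhCl2]2 (trivalent rhodium) activates the single ortho C–H of 2-(benzyloxy)-4-methoxybenzoic acid A4 under carboxylate direction. The sulfoxonium ylide A5 transfers its acylmethylene unit, and the carboxyl closes on the new ketone to give isocoumarin A6.
- For: A4 has only one ortho C–H, so regiochemistry is unambiguous. The ring A oxygens are already differentiated, and the step is catalytic and convergent. As a ring A construction it is probably more dependable than a thermal cycloaddition.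
- Against: A6 is the lactone into which the target's keto ester tends to collapse. Going on requires opening it to keto acid A7, which recloses whenever the carboxyl is activated, so the ketone must be masked in the open form. The di-ortho-substituted acid must then acylate 13, the hindered esterification. Opening, ketalization, esterification, deketalization and debenzylation add about five steps after the key step.
- Comparison: the chosen strategy forms the ester on unhindered acid 8 and never has a free or activated ring A carboxyl beside the ketone.

**Alternative 3:** both bonds at the depside carbonyl are cut, C1(ring A)–C(=O) and C(=O)–O4.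
- Forward key step: Pd(OAc)2 with a wide-bite-angle diphosphine gives zerovalent palladium, which inserts into the C–I bond of aryl iodide A8. Carbon monoxide A9 is taken up to the aroyl palladium species, and the phenoxide of 13 captures it to give depside A10.
- For: it is the most convergent plan, joining two complete halves late in one catalytic step without activating a hindered acid. On convergence it is clearly stronger than the chosen, more linear route.
- Against: the iodide of A8 sits between a methoxy group and the benzylic CH2, so oxidative addition and acyl transfer are slow and reduction competes. After the union, the O2 methyl must be removed selectively beside the O4 methyl, the aryl ester, the benzyl ester and the ketal; a Lewis acidic boron halide would also attack the ketal and the benzyl ester. Acidic ketal hydrolysis beside the aryl ester invites isocoumarin closure on the way to 24. A8 itself needs several steps.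
- Comparison: the chosen strategy takes O2 as a silyl ether and O4 as a methyl ether directly from 18, so no late demethylation is needed, and its side-chain oxygen is unmasked by oxidation, not by acid.

Key step: step 8

Remark on the chemistry: the carbinol carbon in 4 to 23 is a stereocentre that the target does not contain; it is carried as the racemate and removed by the oxidation in step 10.

## Route

Step 1
Reactants: 1 butanal; 2 propargyl bromide (3-bromoprop-1-yne)
Product: 4 hept-1-yn-4-ol (racemic), via allenylzinc bromide 3 (not isolated)
Conditions: Zn dust, THF/sat. aq NH4Cl, 0 °C to rt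
Reagents that add atoms: none
Why: Barbier propargylation; organozinc 3 should add to the aldehyde through its γ-carbon, so the homopropargylic alcohol is the main product, and the new carbinol centre is racemic and later oxidized away.

Step 2
Reactants: 4 hept-1-yn-4-ol
Product: 5 tert-butyl(hept-1-yn-4-yloxy)dimethylsilane (racemic)
Conditions: TBSCl, imidazole, DMF, rt
Reagents that add atoms: tert-butyldimethylsilyl chloride, CC(C)(C)[Si](C)(C)Cl
Why: Standard silylation of a secondary alcohol; the silyl ether masks the future ketone oxygen against the organolithium, the carbodiimide and the hot diene.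

Step 3
Reactants: 5 tert-butyl(hept-1-yn-4-yloxy)dimethylsilane
Product: 8 5-[(tert-butyldimethylsilyl)oxy]oct-2-ynoic acid (racemic), via lithium acetylide 6 (not isolated), via lithium carboxylate 7 (not isolated)
Conditions: n-BuLi, THF, −78 °C; CO2 (g), −78 to 0 °C; then cold 1 M HCl to pH 3
Reagents that add atoms: carbon dioxide, O=C=O
Why: Deprotonation of the terminal alkyne and carboxylation of the acetylide is a reliable route to alk-2-ynoic acids; the secondary silyl ether should survive the brief cold acidification.

Step 4
Reactants: 9 5-propylresorcinol (5-propylbenzene-1,3-diol)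
Product: 11 2,4-dihydroxy-6-propylbenzoic acid, via magnesium salicylate chelate 10 (not isolated)
Conditions: MeOMgOCO2Me (2 M in DMF), 120 °C, N2 stream; then cold 2 M HCl
Reagents that add atoms: methoxymagnesium methyl carbonate (MeOMgOCO2Me), CO[Mg]OC(=O)OC
Why: Kolbe–Schmitt-type ortho-carboxylation through the magnesium phenoxide; the ring carbon ortho to one hydroxyl and para to the other is the most nucleophilic, and chelate 10 holds the carboxyl until the cold acidification.

Step 5
Reactants: 11 2,4-dihydroxy-6-propylbenzoic acid
Product: 13 benzyl 2,4-dihydroxy-6-propylbenzoate, via potassium carboxylate 12 (not isolated)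
Conditions: KHCO3, DMF, rt; BnBr, rt
Reagents that add atoms: benzyl bromide, BrCc1ccccc1
Why: Bicarbonate deprotonates only the carboxylic acid, so the SN2 alkylation should give the benzyl ester and leave both phenols free; room temperature avoids decarboxylation.

Step 6
Reactants: 8 5-[(tert-butyldimethylsilyl)oxy]oct-2-ynoic acid; 13 benzyl 2,4-dihydroxy-6-propylbenzoate
Product: 15 benzyl 4-({5-[(tert-butyldimethylsilyl)oxy]oct-2-ynoyl}oxy)-2-hydroxy-6-propylbenzoate (racemic), via O-acylisourea 14 (not isolated)
Conditions: DCC, DMAP (5 mol%), CH2Cl2, −20 to 0 °C
Reagents that add atoms: none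
Why: Steglich esterification of an unhindered acid; the C2 hydroxyl of 13 is hydrogen-bonded to the ester carbonyl and shielded, so acylation should occur at O4 only, and the low temperature and low catalyst loading limit conjugate addition to the ynoate.

Step 7
Reactants: 16 methyl (E)-3-methoxybut-2-enoate
Product: 18 1,3-dimethoxy-1-(trimethylsilyloxy)buta-1,3-diene (Brassard's diene; ketene acetal geometry not relevant), via lithium dienolate 17 (not isolated)
Conditions: LiN(iPr)2, THF, −78 °C; Me3SiCl, −78 °C to rt; distillation
Reagents that add atoms: chlorotrimethylsilane, C[Si](C)(C)Cl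
Why: Kinetic γ-deprotonation of the vinylogous ester gives the dienolate, which the hard silyl chloride traps on oxygen; this is the established preparation of the diene, which is distilled and used fresh.

Step 8
Reactants: 15 benzyl 4-({5-[(tert-butyldimethylsilyl)oxy]oct-2-ynoyl}oxy)-2-hydroxy-6-propylbenzoate; 18 1,3-dimethoxy-1-(trimethylsilyloxy)buta-1,3-diene
Product: 22 benzyl 4-[(2-{2-[(tert-butyldimethylsilyl)oxy]pentyl}-6-hydroxy-4-methoxybenzoyl)oxy]-2-hydroxy-6-propylbenzoate (racemic), via ring B trimethylsilyl ether 19 (not isolated), via cyclohexa-1,4-diene cycloadduct 20 (not isolated), via bis(trimethylsilyl) ether 21 (not isolated)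
Conditions: 18 (4 equiv in two portions), toluene, 110 °C, sealed tube; then 10% aq citric acid, THF, rt
Reagents that add atoms: none
Why: The first equivalent of 18 should transfer its trimethylsilyl group to the chelated ring B phenol (19), removing the only acidic proton. A thermal (4+2) cycloaddition of normal electron demand then joins the CH2 terminus of the diene, its most nucleophilic carbon, to the β-carbon of the ynoate (C5–C6 of ring A) and the ketene acetal carbon to the α-carbon (C1–C2), giving cyclohexa-1,4-diene 20. 1,4-Elimination of methanol across the mixed ketal carbon and the ring CH2 aromatizes 20 to 21, and the citric acid work-up cleaves both aryl silyl ethers while the secondary tert-butyldimethylsilyl ether stays. The closest known reaction type is the Diels–Alder benzannulation of Brassard-type 1,1,3-trioxygenated dienes with alk-2-ynoates to give 6-alkyl resorcylates. Ring A is closed by an intermolecular cycloaddition in which both new ring bonds form in one event, not by cyclization of a tethered chain. No stereocentre is set: the ketal carbon of 20 is flattened on aromatization and the carbinol carbon stays racemic. The step needs regioselectivity and chemoselectivity; the first follows from the matched polarization of the vinylogous ketene acetal and the ynoate, whose aryloxy group lowers the acceptor orbital further, and the second from the absence of a ketone beside the propargylic CH2, so that allenoate formation does not compete.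

Step 9
Reactants: 22 benzyl 4-[(2-{2-[(tert-butyldimethylsilyl)oxy]pentyl}-6-hydroxy-4-methoxybenzoyl)oxy]-2-hydroxy-6-propylbenzoate
Product: 23 benzyl 2-hydroxy-4-{[2-hydroxy-6-(2-hydroxypentyl)-4-methoxybenzoyl]oxy}-6-propylbenzoate (racemic)
Conditions: HF·pyridine, THF, 0 °C to rt (polyethylene vessel); cold pH 7 buffer work-up, crude used at once
Reagents that add atoms: none
Why: Fluoride-driven cleavage of the silyl ether in a weakly acidic medium; no alkoxide is generated, which should keep the carbinol from attacking the aryl ester during its short lifetime.

Step 10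
Reactants: 23 benzyl 2-hydroxy-4-{[2-hydroxy-6-(2-hydroxypentyl)-4-methoxybenzoyl]oxy}-6-propylbenzoate
Product: 24 benzyl 2-hydroxy-4-{[2-hydroxy-4-methoxy-6-(2-oxopentyl)benzoyl]oxy}-6-propylbenzoate
Conditions: Dess–Martin periodinane, NaHCO3, CH2Cl2, 0 °C to rt
Reagents that add atoms: none
Why: Dess–Martin oxidation of a secondary alcohol under buffered, near-neutral conditions; the chelated, ester-deactivated phenols should not be oxidized, and the stereocentre of the carbinol is removed here.

Step 11
Reactants: 24 benzyl 2-hydroxy-4-{[2-hydroxy-4-methoxy-6-(2-oxopentyl)benzoyl]oxy}-6-propylbenzoate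
Product: 25 2-hydroxy-4-{[2-hydroxy-4-methoxy-6-(2-oxopentyl)benzoyl]oxy}-6-propylbenzoic acid (CNP0187582.0)
Conditions: H2 (1 atm), 10% Pd/C, EtOAc, rt
Reagents that add atoms: none
Why: Hydrogenolysis of the benzyl ester is neutral and should spare the aryl ester and the non-conjugated ketone; the acid is isolated by crystallization without base or heat.

## Compound list

1 | butanal | CCCC=O | starting material
2 | propargyl bromide (3-bromoprop-1-yne) | C#CCBr | starting material
3 | allenylzinc bromide | C=C=C[Zn]Br | intermediate
4 | hept-1-yn-4-ol (racemic) | CCCC(O)CC#C | intermediate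
5 | tert-butyl(hept-1-yn-4-yloxy)dimethylsilane (racemic) | CCCC(O[Si](C)(C)C(C)(C)C)CC#C | intermediate
6 | lithium acetylide of 5 (racemic) | CCCC(O[Si](C)(C)C(C)(C)C)CC#[C-].[Li+] | intermediate
7 | lithium 5-[(tert-butyldimethylsilyl)oxy]oct-2-ynoate (racemic) | CCCC(O[Si](C)(C)C(C)(C)C)CC#CC(=O)[O-].[Li+] | intermediate
8 | 5-[(tert-butyldimethylsilyl)oxy]oct-2-ynoic acid (racemic) | CCCC(O[Si](C)(C)C(C)(C)C)CC#CC(=O)O | intermediate
9 | 5-propylresorcinol (5-propylbenzene-1,3-diol) | CCCc1cc(O)cc(O)c1 | starting material
10 | magnesium chelate of 2,4-dihydroxy-6-propylbenzoate | CCCc1cc(O)cc2O[Mg]OC(=O)c12 | intermediate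
11 | 2,4-dihydroxy-6-propylbenzoic acid | CCCc1cc(O)cc(O)c1C(=O)O | intermediate
12 | potassium 2,4-dihydroxy-6-propylbenzoate | CCCc1cc(O)cc(O)c1C(=O)[O-].[K+] | intermediate
13 | benzyl 2,4-dihydroxy-6-propylbenzoate | CCCc1cc(O)cc(O)c1C(=O)OCc1ccccc1 | intermediate
14 | O-acylisourea from 8 and DCC (racemic) | CCCC(O[Si](C)(C)C(C)(C)C)CC#CC(=O)OC(=NC1CCCCC1)NC1CCCCC1 | intermediate
15 | benzyl 4-({5-[(tert-butyldimethylsilyl)oxy]oct-2-ynoyl}oxy)-2-hydroxy-6-propylbenzoate (racemic) | CCCC(O[Si](C)(C)C(C)(C)C)CC#CC(=O)Oc1cc(O)c(C(=O)OCc2ccccc2)c(CCC)c1 | intermediate
16 | methyl (E)-3-methoxybut-2-enoate | CO/C(C)=C/C(=O)OC | starting material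
17 | lithium dienolate of 16 | C=C(OC)C=C(OC)[O-].[Li+] | intermediate
18 | 1,3-dimethoxy-1-(trimethylsilyloxy)buta-1,3-diene (Brassard's diene; ketene acetal geometry not relevant) | C=C(OC)C=C(OC)O[Si](C)(C)C | intermediate
19 | benzyl 4-({5-[(tert-butyldimethylsilyl)oxy]oct-2-ynoyl}oxy)-6-propyl-2-(trimethylsilyloxy)benzoate (racemic) | CCCC(O[Si](C)(C)C(C)(C)C)CC#CC(=O)Oc1cc(O[Si](C)(C)C)c(C(=O)OCc2ccccc2)c(CCC)c1 | intermediate
20 | cyclohexa-1,4-diene cycloadduct of 19 and 18 (mixture of diastereomers, racemic) | COC1=CC(OC)(O[Si](C)(C)C)C(C(=O)Oc2cc(O[Si](C)(C)C)c(C(=O)OCc3ccccc3)c(CCC)c2)=C(CC(CCC)O[Si](C)(C)C(C)(C)C)C1 | intermediate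
21 | bis(trimethylsilyl) ether of 22 (racemic) | CCCC(O[Si](C)(C)C(C)(C)C)Cc1cc(OC)cc(O[Si](C)(C)C)c1C(=O)Oc1cc(O[Si](C)(C)C)c(C(=O)OCc2ccccc2)c(CCC)c1 | intermediate
22 | benzyl 4-[(2-{2-[(tert-butyldimethylsilyl)oxy]pentyl}-6-hydroxy-4-methoxybenzoyl)oxy]-2-hydroxy-6-propylbenzoate (racemic) | CCCC(O[Si](C)(C)C(C)(C)C)Cc1cc(OC)cc(O)c1C(=O)Oc1cc(O)c(C(=O)OCc2ccccc2)c(CCC)c1 | intermediate
23 | benzyl 2-hydroxy-4-{[2-hydroxy-6-(2-hydroxypentyl)-4-methoxybenzoyl]oxy}-6-propylbenzoate (racemic) | CCCC(O)Cc1cc(OC)cc(O)c1C(=O)Oc1cc(O)c(C(=O)OCc2ccccc2)c(CCC)c1 | intermediate
24 | benzyl 2-hydroxy-4-{[2-hydroxy-4-methoxy-6-(2-oxopentyl)benzoyl]oxy}-6-propylbenzoate | CCCC(=O)Cc1cc(OC)cc(O)c1C(=O)Oc1cc(O)c(C(=O)OCc2ccccc2)c(CCC)c1 | intermediate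
25 | 2-hydroxy-4-{[2-hydroxy-4-methoxy-6-(2-oxopentyl)benzoyl]oxy}-6-propylbenzoic acid (CNP0187582.0) | CCCC(=O)Cc1cc(OC)cc(O)c1C(=O)Oc1cc(O)c(C(=O)O)c(CCC)c1 | target

Total step count: 11
Longest linear sequence: 8 steps (steps 1, 2, 3, 6, 8, 9, 10, 11, from butanal)

## Steps least certain to work

**Step 8 (key step).**
- What may go wrong: the cycloaddition may be outrun by loss of the diene. The β-alkyl ynoate is only moderately activated, while 18 is consumed at 110 °C by proton and silyl transfer to the phenols and by thermal decomposition. The activated aryl ester also offers the silyl ketene acetal a second electrophilic site. On aromatization the silyloxy group may leave in place of the methoxy group, which would leave the methyl on O2.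
- Fallback (sets out from 8, returns at 22): the cycloaddition is moved to an ester with no phenol and no active acyl group, and the depside bond is made afterwards by acylation. Acid 8 is alkylated (BnBr, K2CO3, DMF) to benzyl 5-[(tert-butyldimethylsilyl)oxy]oct-2-ynoate F1. F1 is heated with 18 without solvent and worked up as in step 8 to give benzyl 2-{2-[(tert-butyldimethylsilyl)oxy]pentyl}-6-hydroxy-4-methoxybenzoate F2. Hydrogenolysis (H2, 10% Pd/C, EtOAc) gives 2-{2-[(tert-butyldimethylsilyl)oxy]pentyl}-6-hydroxy-4-methoxybenzoic acid F3, which is condensed with 13 (DCC, toluene) to 22. This gives up the main advantage of the route, since the hindered ester is then formed by acylation, but each step is of a known type.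

**Step 9.**
- What may go wrong: once freed, the carbinol oxygen may attack the aryl ester carbonyl through a six-membered ring and expel ring B as the phenol (intramolecular transesterification), especially if the medium turns basic.
- Fallback (sets out from 4, returns at 24; steps 9 and 10 are bypassed): the ketone is carried as a dioxolane, so no hydroxyl is ever free beside the ester. Alcohol 4 is oxidized (Dess–Martin periodinane, CH2Cl2) to hept-1-yn-4-one F4, handled without base. F4 is ketalized (1,2-bis(trimethylsilyloxy)ethane, catalytic Me3SiOSO2CF3, CH2Cl2, −78 °C) to 2-(prop-2-yn-1-yl)-2-propyl-1,3-dioxolane F5. Carboxylation as in step 3 gives 4-(2-propyl-1,3-dioxolan-2-yl)but-2-ynoic acid F6. Esterification with 13 as in step 6 gives benzyl 2-hydroxy-6-propyl-4-{[4-(2-propyl-1,3-dioxolan-2-yl)but-2-ynoyl]oxy}benzoate F7. Cycloaddition with 18 as in step 8 gives benzyl 2-hydroxy-4-({2-hydroxy-4-methoxy-6-[(2-propyl-1,3-dioxolan-2-yl)methyl]benzoyl}oxy)-6-propylbenzoate F8. Mild hydrolysis (pyridinium p-toluenesulfonate, wet acetone, rt) then gives 24.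

**Step 4.**
- What may go wrong: carboxylation between the two hydroxyls instead of between hydroxyl and propyl group, and decarboxylation of the product during the acidic work-up.
- Fallback (sets out from 9, returns at 11): Vilsmeier–Haack formylation of 9 (POCl3, DMF, 0 °C to rt, then aqueous hydrolysis), whose regiochemistry on 5-alkylresorcinols is secure, gives 2,4-dihydroxy-6-propylbenzaldehyde F9. Chlorite oxidation (NaClO2, NaH2PO4, DMSO/H2O, 0 °C to rt) gives 11.

**Step 6.**
- What may go wrong: conjugate addition of the nucleophilic catalyst or of the phenol to the activated triple bond, and O-to-N acyl shift in 14 to an unreactive N-acylurea.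
- Fallback (sets out from 8, returns at 15): the acyl donor is changed to an isolated acid chloride. Acid 8 is treated with 1-chloro-N,N,2-trimethylprop-1-en-1-amine in CH2Cl2 at 0 °C to give 5-[(tert-butyldimethylsilyl)oxy]oct-2-ynoyl chloride F10. F10 acylates 13 at O4 in the presence of 2,6-dimethylpyridine at −20 °C, with no carbodiimide and no nucleophilic catalyst, to give 15.

## Further compounds

F1 | step 8 | benzyl 5-[(tert-butyldimethylsilyl)oxy]oct-2-ynoate (racemic) | CCCC(O[Si](C)(C)C(C)(C)C)CC#CC(=O)OCc1ccccc1
F2 | step 8 | benzyl 2-{2-[(tert-butyldimethylsilyl)oxy]pentyl}-6-hydroxy-4-methoxybenzoate (racemic) | CCCC(O[Si](C)(C)C(C)(C)C)Cc1cc(OC)cc(O)c1C(=O)OCc1ccccc1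
F3 | step 8 | 2-{2-[(tert-butyldimethylsilyl)oxy]pentyl}-6-hydroxy-4-methoxybenzoic acid (racemic) | CCCC(O[Si](C)(C)C(C)(C)C)Cc1cc(OC)cc(O)c1C(=O)O
F4 | step 9 | hept-1-yn-4-one | CCCC(=O)CC#C
F5 | step 9 | 2-(prop-2-yn-1-yl)-2-propyl-1,3-dioxolane | CCCC1(CC#C)OCCO1
F6 | step 9 | 4-(2-propyl-1,3-dioxolan-2-yl)but-2-ynoic acid | CCCC1(CC#CC(=O)O)OCCO1
F7 | step 9 | benzyl 2-hydroxy-6-propyl-4-{[4-(2-propyl-1,3-dioxolan-2-yl)but-2-ynoyl]oxy}benzoate | CCCC1(CC#CC(=O)Oc2cc(O)c(C(=O)OCc3ccccc3)c(CCC)c2)OCCO1
F8 | step 9 | benzyl 2-hydroxy-4-({2-hydroxy-4-methoxy-6-[(2-propyl-1,3-dioxolan-2-yl)methyl]benzoyl}oxy)-6-propylbenzoate | CCCC1(Cc2cc(OC)cc(O)c2C(=O)Oc2cc(O)c(C(=O)OCc3ccccc3)c(CCC)c2)OCCO1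
F9 | step 4 | 2,4-dihydroxy-6-propylbenzaldehyde | CCCc1cc(O)cc(O)c1C=O
F10 | step 6 | 5-[(tert-butyldimethylsilyl)oxy]oct-2-ynoyl chloride (racemic) | CCCC(O[Si](C)(C)C(C)(C)C)CC#CC(=O)Cl
A1 | alternative 1 | dibenzyl malonate | O=C(CC(=O)OCc1ccccc1)OCc1ccccc1
A2 | alternative 1 | (E)-hept-3-en-2-one | CCC/C=C/C(C)=O
A3 | alternative 1 | benzyl 2,4-dioxo-6-propylcyclohexane-1-carboxylate (racemic, trans; one enantiomer drawn) | CCC[C@@H]1CC(=O)CC(=O)[C@H]1C(=O)OCc1ccccc1
A4 | alternative 2 | 2-(benzyloxy)-4-methoxybenzoic acid | COc1ccc(C(=O)O)c(OCc2ccccc2)c1
A5 | alternative 2 | 1-[dimethyl(oxo)-λ6-sulfanylidene]pentan-2-one | CCCC(=O)C=S(C)(C)=O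
A6 | alternative 2 | 8-(benzyloxy)-6-methoxy-3-propylisochromen-1-one | CCCc1cc2cc(OC)cc(OCc3ccccc3)c2c(=O)o1
A7 | alternative 2 | 2-(benzyloxy)-4-methoxy-6-(2-oxopentyl)benzoic acid | CCCC(=O)Cc1cc(OC)cc(OCc2ccccc2)c1C(=O)O
A8 | alternative 3 | 2-[(2-iodo-3,5-dimethoxyphenyl)methyl]-2-propyl-1,3-dioxolane | CCCC1(Cc2cc(OC)cc(OC)c2I)OCCO1
A9 | alternative 3 | carbon monoxide | [C-]#[O+]
A10 | alternative 3 | benzyl 4-({2,4-dimethoxy-6-[(2-propyl-1,3-dioxolan-2-yl)methyl]benzoyl}oxy)-2-hydroxy-6-propylbenzoate | CCCC1(Cc2cc(OC)cc(OC)c2C(=O)Oc2cc(O)c(C(=O)OCc3ccccc3)c(CCC)c2)OCCO1
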